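**Retrosynthetic overview**
- Feature: in the benzo ring of the indole, bromine sits on the adjacent carbons C5 and C6, C4 and C7 are CH, and C3a/C7a are the fusion atoms. This is the pattern that results when two bromoethynyl arms on pyrrole C4 and C5 join through their bromine-bearing termini.
- Endgame: C2–Br from C2–CO2H (ipso-bromodecarboxylation) and C3–CH2NMe2 from C3–H (Mannich), both leading back to methyl 5,6-dibromo-1-methylindole-2-carboxylate 8.
- Key disconnection: the C5–C6 bond of 8, opened to the pyrrole-fused bis(bromoalkyne) 5 (Bergman cycloaromatization with a hydrogen-atom donor).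
- 5 comes from twofold Sonogashira coupling and silicon-to-bromine exchange on the 4,5-dibromopyrrole ester 2, made from ester 1.
- Ring order: the pyrrole ring is bought in 1; the benzene ring is the only ring formed (step 4).

Key step: step 4

Assumption: amino acid 10 exists as the zwitterion but is drawn and listed in its neutral form; compounds 1, 3 and 6 are taken as commercial.

**Step 1**
Reactants: 1 methyl 1-methyl-1H-pyrrole-2-carboxylate
Product: 2 methyl 4,5-dibromo-1-methyl-1H-pyrrole-2-carboxylate
Conditions: NBS (2.1 equiv), DMF, 0 °C to rt, dark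
Reagents that add atoms: N-bromosuccinimide, O=C1CCC(=O)N1Br
Why: Electrophilic aromatic bromination; the ring nitrogen activates C5 and the 2-ester directs the second bromine to C4, so the deactivated C3 next to the ester should stay free.

**Step 2**
Reactants: 2 methyl 4,5-dibromo-1-methyl-1H-pyrrole-2-carboxylate; 3 ethynyltrimethylsilane
Product: 4 methyl 1-methyl-4,5-bis[(trimethylsilyl)ethynyl]-1H-pyrrole-2-carboxylate
Conditions: 3 (3 equiv), PdCl2(PhCN)2 (5 mol%), [t-Bu3PH]BF4 (10 mol%), CuI (5 mol%), i-Pr2NH, 1,4-dioxane, sealed tube, 50 °C
Reagents that add atoms: none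
Why: Twofold Sonogashira coupling; the electron-rich tri-tert-butylphosphine complex of zerovalent palladium should insert into both electron-rich heteroaryl C–Br bonds under mild conditions that leave the silyl caps in place.

**Step 3**
Reactants: 4 methyl 1-methyl-4,5-bis[(trimethylsilyl)ethynyl]-1H-pyrrole-2-carboxylate
Product: 5 methyl 4,5-bis(bromoethynyl)-1-methyl-1H-pyrrole-2-carboxylate
Conditions: NBS (2.3 equiv), AgNO3 (0.2 equiv), acetone, rt, dark
Reagents that add atoms: N-bromosuccinimide, O=C1CCC(=O)N1Br
Why: AgNO3-catalysed bromodesilylation of alkynylsilanes (ipso-bromination at the silver-activated alkyne terminus), which should outpace bromination of the remaining C3–H of a pyrrole deactivated by one ester and two alkynyl groups.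

**Step 4**
Reactants: 5 methyl 4,5-bis(bromoethynyl)-1-methyl-1H-pyrrole-2-carboxylate; 6 cyclohexa-1,4-diene
Product: 8 methyl 5,6-dibromo-1-methyl-1H-indole-2-carboxylate, via 4,7-didehydroindole diradical 7 (not isolated)
Conditions: cyclohexa-1,4-diene (100 equiv), PhCl (0.005 M), degassed, sealed vessel, 200 °C
Reagents that add atoms: none
Why: Proposed new method: the pyrrole C4=C5 bond holds the two bromoethynyl arms as a cis-enediyne, so heating should bring about Bergman C1–C6 closure between the two bromine-bearing sp carbons to give the σ,σ-1,4-diradical 7, in which the new C5–C6 bond already carries both bromines, and each radical centre then takes one hydrogen atom from cyclohexa-1,4-diene, which ends as benzene. The closest known reaction type is the thermal Bergman cycloaromatization of arene-fused enediynes with hydrogen-atom trapping of the diradical (halogen-capped termini are tolerated in the benzene series); a pyrrole-fused bis(bromoalkyne) has not been closed in this way. The benzene ring is closed in one in-plane union of the two alkyne termini (six-membered carbocycle, C1–C6 mode of the hexa-3-ene-1,5-diyne unit), and no stereocentre is formed. Regiochemistry is fixed because the carbons that bond are the ones bearing bromine, so the halogens can only end at C5 and C6 with C4 and C7 as CH. The step needs C1–C6 closure over C1–C5 (fulvene) closure and hydrogen abstraction over bromine-atom transfer or radical addition to a second alkyne; the rigid planar ene unit without radical-stabilising groups at the termini favours the six-membered closure, and high dilution in a hundredfold excess of the donor should make hydrogen transfer the fastest fate of each aryl radical. The wider exocyclic angles of the five-membered ring raise the barrier, hence 200 °C, and the 2-ester lowers the electron density of the pyrrole enough for it to survive.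

**Step 5**
Reactants: 8 methyl 5,6-dibromo-1-methyl-1H-indole-2-carboxylate
Product: 9 methyl 5,6-dibromo-3-[(dimethylamino)methyl]-1-methyl-1H-indole-2-carboxylate
Conditions: CH2=NMe2+ I− (1.5 equiv), MeCN, 80 °C; aq NaHCO3
Reagents that add atoms: N,N-dimethylmethyleneiminium iodide (Eschenmoser's salt), C=[N+](C)C.[I-]
Why: Mannich aminomethylation at indole C3, the only open position of the pyrrole ring; the preformed iminium ion is electrophilic enough for a nucleus deactivated by the ester and two bromines.

**Step 6**
Reactants: 9 methyl 5,6-dibromo-3-[(dimethylamino)methyl]-1-methyl-1H-indole-2-carboxylate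
Product: 10 5,6-dibromo-3-[(dimethylamino)methyl]-1-methyl-1H-indole-2-carboxylic acid
Conditions: LiOH·H2O (3 equiv), THF/MeOH/H2O, 50 °C; then 1 M HCl to pH 7
Reagents that add atoms: lithium hydroxide, [Li+].[OH-]
Why: Saponification of the methyl ester; aryl bromides and the tertiary amine are inert to hydroxide, and neutralisation to the isoelectric point should release the amino acid as its zwitterion.

**Step 7**
Reactants: 10 5,6-dibromo-3-[(dimethylamino)methyl]-1-methyl-1H-indole-2-carboxylic acid
Product: 11 2,5,6-tribromo-1-methylgramine, 1-(2,5,6-tribromo-1-methyl-1H-indol-3-yl)-N,N-dimethylmethanamine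
Conditions: NBS (1.05 equiv), AcOH/MeCN, 0 °C to rt; aq NaHCO3
Reagents that add atoms: N-bromosuccinimide, O=C1CCC(=O)N1Br
Why: Ipso-bromodecarboxylation of an electron-rich heteroaryl carboxylic acid; with C3 blocked the electrophilic bromine ends at C2 and CO2 leaves in place of a proton, while acetic acid keeps the amine protonated so that N-bromination and loss of the aminomethyl arm after attack at C3 are suppressed.

**Compound list**
1 | methyl 1-methyl-1H-pyrrole-2-carboxylate | COC(=O)c1cccn1C | starting material
2 | methyl 4,5-dibromo-1-methyl-1H-pyrrole-2-carboxylate | COC(=O)c1cc(Br)c(Br)n1C | intermediate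
3 | ethynyltrimethylsilane | C#C[Si](C)(C)C | starting material
4 | methyl 1-methyl-4,5-bis[(trimethylsilyl)ethynyl]-1H-pyrrole-2-carboxylate | COC(=O)c1cc(C#C[Si](C)(C)C)c(C#C[Si](C)(C)C)n1C | intermediate
5 | methyl 4,5-bis(bromoethynyl)-1-methyl-1H-pyrrole-2-carboxylate | COC(=O)c1cc(C#CBr)c(C#CBr)n1C | intermediate
6 | cyclohexa-1,4-diene | C1=CCC=CC1 | starting material
7 | methyl 5,6-dibromo-1-methyl-4,7-didehydro-1H-indole-2-carboxylate (σ,σ-diradical, radical centres at C4 and C7) | COC(=O)c1cc2[c]c(Br)c(Br)[c]c2n1C | intermediate
8 | methyl 5,6-dibromo-1-methyl-1H-indole-2-carboxylate | COC(=O)c1cc2cc(Br)c(Br)cc2n1C | intermediate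
9 | methyl 5,6-dibromo-3-[(dimethylamino)methyl]-1-methyl-1H-indole-2-carboxylate | COC(=O)c1c(CN(C)C)c2cc(Br)c(Br)cc2n1C | intermediate
10 | 5,6-dibromo-3-[(dimethylamino)methyl]-1-methyl-1H-indole-2-carboxylic acid | OC(=O)c1c(CN(C)C)c2cc(Br)c(Br)cc2n1C | intermediate
11 | 2,5,6-tribromo-1-methylgramine | CN(C)Cc1c(Br)n(C)c2cc(Br)c(Br)cc12 | target

**Total step count:** 7
**Longest linear sequence:** 7 steps (1 → 2 → 4 → 5 → 8 → 9 → 10 → 11)

**Steps most likely to fail**

1. Step 4 (Proposed new method). At the temperature the wide five-membered-ring enediyne demands, thermal loss of bromine from the bromoalkynes, bromine-atom transfer to the aryl radicals and radical oligomerisation may outrun the closure.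
The fallback uses known chemistry only, sets out from ethynyltrimethylsilane 3 and comes back at target 11. It builds the pyrrole ring onto a benzene that already carries the two bromines.
   - 3 is aminomethylated with paraformaldehyde and dimethylamine under CuI catalysis (alkyne Mannich reaction) to N,N-dimethyl-3-(trimethylsilyl)prop-2-yn-1-amine F1.
   - Commercial 3,4-dibromoaniline is iodinated with N-iodosuccinimide at the unhindered position ortho to nitrogen to give 4,5-dibromo-2-iodoaniline F2.
   - Larock heteroannulation of F2 with F1 (Pd(OAc)2, Na2CO3, LiCl, DMF, 100 °C) reacts at the C–I bond only and places silicon at C2, giving 1-[5,6-dibromo-2-(trimethylsilyl)-1H-indol-3-yl]-N,N-dimethylmethanamine F3.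
   - N-Methylation of the sodium indolide (NaH, then MeI 1.0 equiv, DMF, 0 °C) gives 1-[5,6-dibromo-1-methyl-2-(trimethylsilyl)-1H-indol-3-yl]-N,N-dimethylmethanamine F4.
   - Ipso-bromodesilylation at C2 with NBS in AcOH/MeCN gives 11.

2. Step 7. Oxidation of the amine by the brominating agent, or attack at C3 followed by loss of the aminomethyl arm, may compete with decarboxylative bromination at C2.
The fallback sets out from 8 and comes back at 11. It brings in the C2 bromine together with the C3 carbon from an oxindole and introduces the amine last.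
   - Saponification of 8 (LiOH, then HCl) gives 5,6-dibromo-1-methyl-1H-indole-2-carboxylic acid F5.
   - Protodecarboxylation (Ag2CO3 cat., AcOH, DMSO, 120 °C) gives 5,6-dibromo-1-methyl-1H-indole F6.
   - Oxidation with pyridinium tribromide in t-BuOH/H2O gives 3,3,5,6-tetrabromo-1-methylindolin-2-one F7.
   - Reduction with Zn dust in AcOH gives 5,6-dibromo-1-methylindolin-2-one F8.
   - Vilsmeier-type bromoformylation (POBr3, DMF, CHCl3, reflux) gives 2,5,6-tribromo-1-methyl-1H-indole-3-carbaldehyde F9.
   - Reductive amination (Me2NH, NaBH(OAc)3, AcOH, 1,2-dichloroethane) gives 11.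

3. Step 5. Attack of the iminium ion at C3 may be too slow on a nucleus deactivated by the ester and two bromines, or may revert under forcing conditions.
The fallback sets out from 8 and comes back at 9. It installs the C3 carbon irreversibly at the aldehyde oxidation level.
   - Vilsmeier–Haack formylation (POCl3, DMF, 80 °C; aqueous NaOAc) gives methyl 5,6-dibromo-3-formyl-1-methyl-1H-indole-2-carboxylate F10.
   - Reductive amination (Me2NH, NaBH(OAc)3, AcOH, 1,2-dichloroethane) gives 9.

**Further compounds**
F1 | step 4 | N,N-dimethyl-3-(trimethylsilyl)prop-2-yn-1-amine | CN(C)CC#C[Si](C)(C)C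
F2 | step 4 | 4,5-dibromo-2-iodoaniline | Nc1cc(Br)c(Br)cc1I
F3 | step 4 | 1-[5,6-dibromo-2-(trimethylsilyl)-1H-indol-3-yl]-N,N-dimethylmethanamine | CN(C)Cc1c([Si](C)(C)C)[nH]c2cc(Br)c(Br)cc12
F4 | step 4 | 1-[5,6-dibromo-1-methyl-2-(trimethylsilyl)-1H-indol-3-yl]-N,N-dimethylmethanamine | CN(C)Cc1c([Si](C)(C)C)n(C)c2cc(Br)c(Br)cc12
F5 | step 7 | 5,6-dibromo-1-methyl-1H-indole-2-carboxylic acid | OC(=O)c1cc2cc(Br)c(Br)cc2n1C
F6 | step 7 | 5,6-dibromo-1-methyl-1H-indole | Cn1ccc2cc(Br)c(Br)cc21
F7 | step 7 | 3,3,5,6-tetrabromo-1-methylindolin-2-one | CN1C(=O)C(Br)(Br)c2cc(Br)c(Br)cc21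
F8 | step 7 | 5,6-dibromo-1-methylindolin-2-one | CN1C(=O)Cc2cc(Br)c(Br)cc21
F9 | step 7 | 2,5,6-tribromo-1-methyl-1H-indole-3-carbaldehyde | Cn1c(Br)c(C=O)c2cc(Br)c(Br)cc21
F10 | step 5 | methyl 5,6-dibromo-3-formyl-1-methyl-1H-indole-2-carboxylate | COC(=O)c1c(C=O)c2cc(Br)c(Br)cc2n1C
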